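The hydroazulene is disconnected at C4–C5 and C1–C2, the two bonds that tie the cyclopentane to the seven-membered ring. Within that ring C1, C5 and C6 are the α-, β- and γ-carbons of the C10 ketone. One flask can therefore add a 3-methylbut-1-en-2-yl cuprate to C5 of (S)-4-silyloxy-2-methylcyclohept-2-enone, anti to the C6 silyloxy group, and allylate the C1 enolate anti to the new substituent, so that C6 fixes C5 and the quaternary C1. Ring-closing metathesis then joins C3 to C4, and the C6 hydroxyl steers oxygen onto C4 before the enone and the ester are completed.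

Key step: step 7

Numbering used throughout (target atoms): C1 quaternary C–CH3, C2/C3 CH2, C4 C(OH)iPr, C5 ring-fusion CH, C6 CH–O, C7 CH2, C8(CH3)=C9, C10 C=O. In azulene names C1 = C8a, C4 = C3, C5 = C3a, C6 = C4, C8 = C6, C10 = C8; the target is then (3R,3aS,4S,8aS).

Remark on configuration: the silyloxy carbon of enone 6 must be (S); it becomes C6, and the key product 11 is (2S,3S,4S).

Assumption: of the two pseudoenantiomeric cinchona catalysts available for step 2, the one that gives (S)-3 is used; the other one gives the enantiomeric series.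

Step 1
Reactants: 1 cyclohepta-1,3-diene
Product: 2 (1R,5S)-6,7-dioxabicyclo[3.2.2]non-8-ene (meso endoperoxide)
Conditions: O2, TPP (cat.), visible light, CH2Cl2, 0 °C
Reagents that add atoms: dioxygen, O=O
Why: Singlet oxygen adds across the s-cis diene in a [4+2] photooxygenation, which can only give the cis-bridged meso peroxide.

Step 2
Reactants: 2 (1R,5S)-6,7-dioxabicyclo[3.2.2]non-8-ene
Product: 3 (S)-4-hydroxycyclohept-2-en-1-one
Conditions: O-acetylcupreidine-type cinchona catalyst (10 mol%), CH2Cl2, rt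
Reagents that add atoms: none
Why: In this enantioselective Kornblum–DeLaMare rearrangement the chiral amine removes one of the two enantiotopic bridgehead hydrogens with O–O cleavage, so the untouched bridgehead carbon becomes the carbinol stereocentre (later C6) under catalyst control.

Step 3
Reactants: 3 (S)-4-hydroxycyclohept-2-en-1-one
Product: 4 (S)-4-[(tert-butyldimethylsilyl)oxy]cyclohept-2-en-1-one
Conditions: TBSCl, imidazole, DMF, 0 °C to rt
Reagents that add atoms: tert-butyldimethylsilyl chloride, CC(C)(C)[Si](C)(C)Cl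
Why: Imidazole-mediated silylation of the secondary alcohol is neutral enough to leave the γ-oxygenated enone and its stereocentre untouched.

Step 4
Reactants: 4 (S)-4-[(tert-butyldimethylsilyl)oxy]cyclohept-2-en-1-one
Product: 5 (S)-4-[(tert-butyldimethylsilyl)oxy]-2-iodocyclohept-2-en-1-one
Conditions: I2, pyridine, CH2Cl2, 0 °C to rt
Reagents that add atoms: iodine, II
Why: Johnson α-iodination (pyridine conjugate addition, iodination of the enolate, elimination of pyridine) places iodine only on the enone α-carbon, the future C1.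

Step 5
Reactants: 5 (S)-4-[(tert-butyldimethylsilyl)oxy]-2-iodocyclohept-2-en-1-one
Product: 6 (S)-4-[(tert-butyldimethylsilyl)oxy]-2-methylcyclohept-2-en-1-one
Conditions: Me4Sn, Pd2(dba)3 (cat.), AsPh3, CuI (cat.), NMP, 70 °C
Reagents that add atoms: tetramethylstannane, C[Sn](C)(C)C
Why: Stille coupling of an α-iodoenone with a methylstannane proceeds under neutral conditions, so the base-sensitive γ-silyloxy stereocentre is not endangered.

Step 6
Reactants: 7 2-bromo-3-methylbut-1-ene
Product: 8 (3-methylbut-1-en-2-yl)magnesium bromide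
Conditions: Mg turnings, THF, rt to 40 °C
Reagents that add atoms: magnesium, [Mg]
Why: Grignard formation by magnesium insertion into the alkenyl C–Br bond gives the nucleophile that carries C4 and the isopropyl group.

Step 7
Reactants: 6 (S)-4-[(tert-butyldimethylsilyl)oxy]-2-methylcyclohept-2-en-1-one; 8 (3-methylbut-1-en-2-yl)magnesium bromide; 9 allyl bromide
Product: 11 (2S,3S,4S)-4-[(tert-butyldimethylsilyl)oxy]-2-methyl-3-(3-methylbut-1-en-2-yl)-2-(prop-2-en-1-yl)cycloheptan-1-one, via bromomagnesium enolate 10 (not isolated)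
Conditions: 8 (2.4 equiv), CuBr·SMe2 (1.2 equiv), THF, −78 °C; 6, −78 to −40 °C; then DMPU, 9 (5 equiv), −40 to 0 °C
Reagents that add atoms: none
Why: The magnesium dialkenylcuprate forms a π-complex with the enone and transfers one alkenyl group to C5 by oxidative addition and reductive elimination, leaving the C1=C10 bromomagnesium enolate 10, which DMPU activates for SN2 C-allylation by 9 at C1. The closest known reaction type is the three-component coupling of 4-silyloxycycloalkenones (conjugate addition followed by trans-selective enolate alkylation), together with the vicinal dialkylation of 2-methylcycloalkenones to α-quaternary ketones. No ring is closed in this step. C5 is controlled by the C6 silyloxy group, whose bulk and allylic C–O bond send the cuprate to the opposite face, and C1 is controlled by the new C5 alkenyl group, which shields its own face of the planar enolate so that the allyl group enters trans to it. The step needs 1,4- rather than 1,2-addition (secured by copper) and C-allylation without enolate equilibration (secured by the regiospecifically formed tetrasubstituted enolate, excess soft electrophile, polar additive and low temperature). It also needs retention of the C6–O bond, which is secured because a silyl ether is not expelled reductively and sits on C6, not on the carbon next to the enolate carbon.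

Step 8
Reactants: 11 (2S,3S,4S)-4-[(tert-butyldimethylsilyl)oxy]-2-methyl-3-(3-methylbut-1-en-2-yl)-2-(prop-2-en-1-yl)cycloheptan-1-one
Product: 12 (3aS,4S,8aS)-4-[(tert-butyldimethylsilyl)oxy]-8a-methyl-3-(propan-2-yl)-3a,4,5,6,7,8a-hexahydroazulen-8(1H)-one
Conditions: Grubbs II (5–10 mol%), toluene (high dilution), 80 °C
Reagents that add atoms: none
Why: Ring-closing metathesis loads ruthenium on the unhindered allyl terminus and closes onto the 1,1-disubstituted alkene to give the trisubstituted C3=C4 cyclopentene, the trans-diequatorial side chains on the seven-membered ring being well placed for a trans-fused five-membered ring.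

Step 9
Reactants: 12 (3aS,4S,8aS)-4-[(tert-butyldimethylsilyl)oxy]-8a-methyl-3-(propan-2-yl)-3a,4,5,6,7,8a-hexahydroazulen-8(1H)-one
Product: 14 (3aS,4S,8aS)-4-[(tert-butyldimethylsilyl)oxy]-8a-methyl-3-(propan-2-yl)-3a,4,5,8a-tetrahydroazulen-8(1H)-one, via TMS enol ether 13 (not isolated)
Conditions: LDA, TMSCl, THF, −78 °C; then crude 13, Pd(OAc)2 (1.1 equiv), MeCN, rt
Reagents that add atoms: chlorotrimethylsilane, C[Si](C)(C)Cl (silyl group present in 13 only)
Why: Saegusa–Ito dehydrogenation is regiochemically unambiguous here because the C10 ketone can enolise only toward C9, C1 being quaternary, so the C8=C9 enone is the only possible product.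

Step 10
Reactants: 14 (3aS,4S,8aS)-4-[(tert-butyldimethylsilyl)oxy]-8a-methyl-3-(propan-2-yl)-3a,4,5,8a-tetrahydroazulen-8(1H)-one
Product: 16 (3aS,4S,8aS)-4-[(tert-butyldimethylsilyl)oxy]-6,8a-dimethyl-3-(propan-2-yl)-3a,4,5,8a-tetrahydroazulen-8(1H)-one, via TMS enol ether 15 (not isolated)
Conditions: Me2CuLi (from MeLi, CuI), TMSCl, THF/Et2O, −78 °C; then crude 15, Pd(OAc)2 (1.1 equiv), MeCN, rt to 40 °C
Reagents that add atoms: lithium dimethylcuprate, [Li+].C[Cu-]C; chlorotrimethylsilane, C[Si](C)(C)Cl (silyl group present in 15 only)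
Why: TMSCl-accelerated cuprate conjugate addition puts the methyl group on C8 and traps the C9=C10 enol ether, and a second Saegusa–Ito dehydrogenation restores the C8=C9 double bond, which removes the transient C8 stereocentre.

Step 11
Reactants: 16 (3aS,4S,8aS)-4-[(tert-butyldimethylsilyl)oxy]-6,8a-dimethyl-3-(propan-2-yl)-3a,4,5,8a-tetrahydroazulen-8(1H)-one
Product: 17 (3aS,4S,8aS)-4-hydroxy-6,8a-dimethyl-3-(propan-2-yl)-3a,4,5,8a-tetrahydroazulen-8(1H)-one
Conditions: HF·pyridine, pyridine/THF, 0 °C to rt
Reagents that add atoms: none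
Why: Fluoride-mediated Si–O cleavage under buffered, weakly acidic conditions frees the C6 hydroxyl without the vinylogous β-elimination that a basic fluoride source could provoke in this δ-oxygenated enone.

Step 12
Reactants: 17 (3aS,4S,8aS)-4-hydroxy-6,8a-dimethyl-3-(propan-2-yl)-3a,4,5,8a-tetrahydroazulen-8(1H)-one
Product: 18 (2S,3R,3aS,4S,8aS)-2,3-epoxy-4-hydroxy-6,8a-dimethyl-3-(propan-2-yl)-2,3,3a,4,5,8a-hexahydroazulen-8(1H)-one (epoxide oxygen trans to H5)
Conditions: VO(acac)2 (cat.), t-BuOOH, CH2Cl2, 0 °C to rt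
Reagents that add atoms: tert-butyl hydroperoxide, CC(C)(C)OO
Why: In this vanadium-catalysed hydroxyl-directed epoxidation the vanadate ester of the homoallylic C6–OH delivers the peroxide oxygen to the face of the electron-rich C3=C4 bond on which C6 lies (trans to H5), which sets C4, while the electron-poor enone alkene does not react.

Step 13
Reactants: 18 (2S,3R,3aS,4S,8aS)-2,3-epoxy-4-hydroxy-6,8a-dimethyl-3-(propan-2-yl)-2,3,3a,4,5,8a-hexahydroazulen-8(1H)-one
Product: 19 (3R,3aS,4S,8aS)-6,8a-dimethyl-3-(propan-2-yl)-1,2,3,3a,4,5,8,8a-octahydroazulene-3,4,8-triol (mixture of C10 epimers)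
Conditions: LiAlH4, THF, 0 °C to reflux; Rochelle-salt work-up
Reagents that add atoms: none
Why: Hydride opens the trisubstituted epoxide by SN2 attack at the secondary carbon C3 from the face opposite the oxygen, leaving the C4–O bond and its configuration intact, while 1,2-reduction of the β,β-disubstituted enone gives an allylic alcohol whose configuration is irrelevant.

Step 14
Reactants: 19 (3R,3aS,4S,8aS)-6,8a-dimethyl-3-(propan-2-yl)-1,2,3,3a,4,5,8,8a-octahydroazulene-3,4,8-triol
Product: 20 (3R,3aS,4S,8aS)-3,4-dihydroxy-6,8a-dimethyl-3-(propan-2-yl)-2,3,3a,4,5,8a-hexahydroazulen-8(1H)-one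
Conditions: activated MnO2 (excess), CH2Cl2, rt
Reagents that add atoms: none
Why: Manganese dioxide oxidation is selective for the allylic C10 alcohol, so the enone returns while the saturated secondary C6–OH and the tertiary C4–OH stay free.

Step 15
Reactants: 20 (3R,3aS,4S,8aS)-3,4-dihydroxy-6,8a-dimethyl-3-(propan-2-yl)-2,3,3a,4,5,8a-hexahydroazulen-8(1H)-one; 21 3,4,5-trimethoxybenzoyl chloride
Product: 22 (3R,3aS,4S,8aS)-3-hydroxy-6,8a-dimethyl-8-oxo-3-(propan-2-yl)-1,2,3,3a,4,5,8,8a-octahydroazulen-4-yl 3,4,5-trimethoxybenzoate (CNP0218356.1)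
Conditions: DMAP, Et3N, CH2Cl2, 0 °C to rt
Reagents that add atoms: none
Why: DMAP-catalysed acylation with the acid chloride esterifies the only secondary alcohol (C6–OH) with retention, the tertiary C4–OH being too hindered to compete under these mild conditions.

Compound list
1 | cyclohepta-1,3-diene | C1=CC=CCCC1 | starting material
2 | (1R,5S)-6,7-dioxabicyclo[3.2.2]non-8-ene (meso) | C1C[C@@H]2C=C[C@H](C1)OO2 | intermediate
3 | (S)-4-hydroxycyclohept-2-en-1-one | O=C1C=C[C@@H](O)CCC1 | intermediate
4 | (S)-4-[(tert-butyldimethylsilyl)oxy]cyclohept-2-en-1-one | O=C1C=C[C@@H](O[Si](C)(C)C(C)(C)C)CCC1 | intermediate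
5 | (S)-4-[(tert-butyldimethylsilyl)oxy]-2-iodocyclohept-2-en-1-one | O=C1C(I)=C[C@@H](O[Si](C)(C)C(C)(C)C)CCC1 | intermediate
6 | (S)-4-[(tert-butyldimethylsilyl)oxy]-2-methylcyclohept-2-en-1-one | CC1=C[C@@H](O[Si](C)(C)C(C)(C)C)CCCC1=O | intermediate
7 | 2-bromo-3-methylbut-1-ene | CC(C)C(Br)=C | starting material
8 | (3-methylbut-1-en-2-yl)magnesium bromide | CC(C)C(=C)[Mg]Br | intermediate
9 | allyl bromide | C=CCBr | starting material
10 | bromomagnesium (3S,4S)-4-[(tert-butyldimethylsilyl)oxy]-2-methyl-3-(3-methylbut-1-en-2-yl)cyclohept-1-en-1-olate | CC1=C(O[Mg]Br)CCC[C@H](O[Si](C)(C)C(C)(C)C)[C@H]1C(=C)C(C)C | intermediate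
11 | (2S,3S,4S)-4-[(tert-butyldimethylsilyl)oxy]-2-methyl-3-(3-methylbut-1-en-2-yl)-2-(prop-2-en-1-yl)cycloheptan-1-one | C=CC[C@]1(C)C(=O)CCC[C@H](O[Si](C)(C)C(C)(C)C)[C@H]1C(=C)C(C)C | intermediate
12 | (3aS,4S,8aS)-4-[(tert-butyldimethylsilyl)oxy]-8a-methyl-3-(propan-2-yl)-3a,4,5,6,7,8a-hexahydroazulen-8(1H)-one | CC(C)(C)[Si](C)(C)O[C@H]1CCCC(=O)[C@@]2(C)CC=C(C(C)C)[C@H]12 | intermediate
13 | (3aS,4S,8aS)-4-[(tert-butyldimethylsilyl)oxy]-8a-methyl-3-(propan-2-yl)-8-[(trimethylsilyl)oxy]-1,3a,4,5,6,8a-hexahydroazulene | CC(C)(C)[Si](C)(C)O[C@H]1CCC=C(O[Si](C)(C)C)[C@@]2(C)CC=C(C(C)C)[C@H]12 | intermediate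
14 | (3aS,4S,8aS)-4-[(tert-butyldimethylsilyl)oxy]-8a-methyl-3-(propan-2-yl)-3a,4,5,8a-tetrahydroazulen-8(1H)-one | CC(C)(C)[Si](C)(C)O[C@H]1CC=CC(=O)[C@@]2(C)CC=C(C(C)C)[C@H]12 | intermediate
15 | (3aS,4S,8aS)-4-[(tert-butyldimethylsilyl)oxy]-6,8a-dimethyl-3-(propan-2-yl)-8-[(trimethylsilyl)oxy]-1,3a,4,5,6,8a-hexahydroazulene (C8 epimers, target numbering) | CC(C)(C)[Si](C)(C)O[C@H]1CC(C)C=C(O[Si](C)(C)C)[C@@]2(C)CC=C(C(C)C)[C@H]12 | intermediate
16 | (3aS,4S,8aS)-4-[(tert-butyldimethylsilyl)oxy]-6,8a-dimethyl-3-(propan-2-yl)-3a,4,5,8a-tetrahydroazulen-8(1H)-one | CC(C)(C)[Si](C)(C)O[C@H]1CC(C)=CC(=O)[C@@]2(C)CC=C(C(C)C)[C@H]12 | intermediate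
17 | (3aS,4S,8aS)-4-hydroxy-6,8a-dimethyl-3-(propan-2-yl)-3a,4,5,8a-tetrahydroazulen-8(1H)-one | O[C@H]1CC(C)=CC(=O)[C@@]2(C)CC=C(C(C)C)[C@H]12 | intermediate
18 | (2S,3R,3aS,4S,8aS)-2,3-epoxy-4-hydroxy-6,8a-dimethyl-3-(propan-2-yl)-2,3,3a,4,5,8a-hexahydroazulen-8(1H)-one | O[C@H]1CC(C)=CC(=O)[C@@]2(C)C[C@@H]3O[C@]3(C(C)C)[C@H]12 | intermediate
19 | (3R,3aS,4S,8aS)-6,8a-dimethyl-3-(propan-2-yl)-1,2,3,3a,4,5,8,8a-octahydroazulene-3,4,8-triol (C10 epimers, target numbering) | O[C@H]1CC(C)=CC(O)[C@@]2(C)CC[C@@](O)(C(C)C)[C@H]12 | intermediate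
20 | (3R,3aS,4S,8aS)-3,4-dihydroxy-6,8a-dimethyl-3-(propan-2-yl)-2,3,3a,4,5,8a-hexahydroazulen-8(1H)-one | O[C@H]1CC(C)=CC(=O)[C@@]2(C)CC[C@@](O)(C(C)C)[C@H]12 | intermediate
21 | 3,4,5-trimethoxybenzoyl chloride | COc1cc(cc(OC)c1OC)C(Cl)=O | starting material
22 | (3R,3aS,4S,8aS)-3-hydroxy-6,8a-dimethyl-8-oxo-3-(propan-2-yl)-1,2,3,3a,4,5,8,8a-octahydroazulen-4-yl 3,4,5-trimethoxybenzoate | COc1cc(C(=O)O[C@H]2CC(C)=CC(=O)[C@@]3(C)CC[C@@](O)(C(C)C)[C@H]23)cc(OC)c1OC | target

Total step count: 15. Longest linear sequence: 14 steps (steps 1–5 and 7–15); step 6 prepares the Grignard reagent on a side branch.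

Steps most likely to fail

Step 7. The hindered tetrasubstituted magnesium enolate may be allylated at carbon too slowly, so that proton exchange, O-allylation or attack on the wrong face of C1 competes. Transfer of the branched alkenyl group to the crowded C5 may also be incomplete. The fallback sets out from 6 (with 8) and returns at 11. Enolate 10 is generated as in step 7 and quenched on oxygen with allyl chloroformate to give allyl (3S,4S)-4-[(tert-butyldimethylsilyl)oxy]-2-methyl-3-(3-methylbut-1-en-2-yl)cyclohept-1-en-1-yl carbonate F1. This is isolated and treated with Pd2(dba)3/PPh3 in THF at rt, with a PHOX ligand of the matching sense if substrate control proves insufficient. Decarboxylative Tsuji allylation then forms the C1–C2 bond under neutral conditions, trans to the C5 alkenyl group, to give 11.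

Step 12. Oxygen may be delivered to the wrong face of C3=C4, because the face to which the C6 hydroxyl must direct also carries the axial C1 methyl group, or an undirected background epoxidation may take over. The fallback sets out from 17 and returns at 20, which also makes steps 13 and 14 unnecessary.
- Boc2O/DMAP converts 17 into tert-butyl (3aS,4S,8aS)-6,8a-dimethyl-8-oxo-3-(propan-2-yl)-1,3a,4,5,8,8a-hexahydroazulen-4-yl carbonate F2.
- IBr in toluene at −80 °C triggers iodocarbonate cyclisation to the C3-iodo C4,C6-cyclic carbonate F3. The six-membered carbonate can bridge from C6 only to the C4 face cis to C6, so the tether enforces the C4 configuration.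
- Bu3SnH/AIBN removes the iodine to give the C4,C6-cyclic carbonate F4.
- K2CO3 in MeOH at rt cleaves the carbonate to 20.

Step 13. Conjugate reduction of the enone may compete with 1,2-reduction, or the hindered epoxide may open incompletely or with the wrong orientation under forcing hydride conditions. The fallback sets out from 18 and returns at 20, so that C10 never leaves the ketone level and step 14 is not needed. Sodium phenylselenolate (from PhSeSePh and NaBH4 in EtOH, with no excess hydride) opens the epoxide by SN2 attack at C3 to give the C3-phenylselanyl derivative of 20, F5, with selenium trans to the C4 hydroxyl. Bu3SnH/AIBN in toluene at 80 °C then removes selenium by radical reduction to give 20.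

Further compounds
F1 | step 7 | allyl (3S,4S)-4-[(tert-butyldimethylsilyl)oxy]-2-methyl-3-(3-methylbut-1-en-2-yl)cyclohept-1-en-1-yl carbonate | CC1=C(OC(=O)OCC=C)CCC[C@H](O[Si](C)(C)C(C)(C)C)[C@H]1C(=C)C(C)C
F2 | step 12 | tert-butyl (3aS,4S,8aS)-6,8a-dimethyl-8-oxo-3-(propan-2-yl)-1,3a,4,5,8,8a-hexahydroazulen-4-yl carbonate | CC(C)(C)OC(=O)O[C@H]1CC(C)=CC(=O)[C@@]2(C)CC=C(C(C)C)[C@H]12
F3 | step 12 | C3-iodo C4,C6-cyclic carbonate of 20 (iodine trans to the C4–O bond) | O=C1O[C@H]2CC(C)=CC(=O)[C@@]3(C)C[C@@H](I)[C@@](O1)(C(C)C)[C@H]23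
F4 | step 12 | C4,C6-cyclic carbonate of 20 | O=C1O[C@H]2CC(C)=CC(=O)[C@@]3(C)CC[C@@](O1)(C(C)C)[C@H]23
F5 | step 13 | C3-phenylselanyl derivative of 20 (selenium trans to the C4 hydroxyl) | O[C@H]1CC(C)=CC(=O)[C@@]2(C)C[C@@H]([Se]c3ccccc3)[C@@](O)(C(C)C)[C@H]12
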